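**Plan**
1. Retrosynthetic cuts, in order: the MOM cap on O7; then the bond from C2 of the dihydropyranone ring to C6 of the dimethylchromane ring, giving chromone 7 and boronic acid 18; then the C8–CH2 (prenyl) bond of the chromone, traced back to an aryl 1,1-dimethylallyl ether; in 18 the C6–B bond, the C8–prenyl bond and the two bonds that close the chromane ring.
2. Enabling feature: C2 of the pyranone ring carries O1 and lies β to the C4 ketone, so at the chromone oxidation level (C2=C3) it is the flat, prochiral β-carbon of a vinylogous ester; chromane C6 has hydrogens on both neighbours (C5, C7), so it can carry boron and transmetalate unhindered.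
3. Forward, chromone half: the pyranone ring is bought intact in 7-hydroxychromone; the prenyl group is brought to C8 by O-propargylation, semihydrogenation and aromatic Claisen rearrangement; O7 is then capped.
4. Forward, chromane half: the chromane ring is made from 4-bromophenol and isoprene, followed by C8 iodination, prenylation through the aryl Grignard, and Br-to-B exchange.
5. Union and end: a catalytic asymmetric conjugate arylation saturates C2=C3 and joins the halves; MOM removal finishes the route.
6. Stereochemistry: the only stereocentre (C2, S) is set in the union by a chiral pyridine–oxazoline palladium catalyst (aryl delivered to the Re face of C2); no later step is basic enough to open the pyranone ring.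

Key step: step 9

Assumption: the sense of induction of the pyridine–oxazoline palladium catalyst on chromones is taken to parallel that on β-substituted cyclic enones, so the (R)-ligand should give the (2S)-flavanone; if the sense proves opposite, the (S)-ligand is used with no other change.

**Step 1**
Reactants: 1 7-hydroxy-4H-chromen-4-one; 2 3-chloro-3-methylbut-1-yne
Product: 3 7-[(2-methylbut-3-yn-2-yl)oxy]-4H-chromen-4-one
Conditions: K2CO3, KI (cat.), CuI (cat.), acetone, 55 °C
Reagents that add atoms: 3-chloro-3-methylbut-1-yne (compound 2), CC(C)(Cl)C#C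
Why: Copper-assisted O-alkylation of the single, acidic C7 phenol with the tertiary propargylic chloride is the standard entry to aryl 1,1-dimethylpropargyl ethers, and the chromone tolerates carbonate in acetone.

**Step 2**
Reactants: 3 7-[(2-methylbut-3-yn-2-yl)oxy]-4H-chromen-4-one
Product: 4 7-[(2-methylbut-3-en-2-yl)oxy]-4H-chromen-4-one
Conditions: H2 (1 atm), Pb-poisoned Pd/CaCO3, quinoline, EtOAc, rt, stopped after one equivalent
Reagents that add atoms: none
Why: Semihydrogenation of a terminal alkyne over poisoned palladium should stop at the alkene, and the C2=C3 bond of the vinylogous ester is not reduced under these conditions.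

**Step 3**
Reactants: 4 7-[(2-methylbut-3-en-2-yl)oxy]-4H-chromen-4-one
Product: 6 7-hydroxy-8-(3-methylbut-2-en-1-yl)-4H-chromen-4-one, via ortho-dienone 5 (not isolated)
Conditions: PhNEt2, 130 °C
Reagents that add atoms: none
Why: The aromatic Claisen rearrangement ([3,3]) of the 1,1-dimethylallyl ether delivers the 3-methylbut-2-enyl group to the ortho carbon and tautomerises to the phenol; C8 should be preferred over C6 because the C7–C8 bond of the benzopyranone has the higher double-bond character, as in 7-allyloxy coumarins and chromones.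

**Step 4**
Reactants: 6 7-hydroxy-8-(3-methylbut-2-en-1-yl)-4H-chromen-4-one
Product: 7 7-(methoxymethoxy)-8-(3-methylbut-2-en-1-yl)-4H-chromen-4-one
Conditions: MOMCl, K2CO3, acetone, rt
Reagents that add atoms: chloromethyl methyl ether, COCCl
Why: Williamson-type O-alkylation of the phenoxide gives an acetal cap that should survive the mildly acidic aqueous palladium step and keeps the phenol from adding to the neighbouring prenyl alkene under Pd(II).

**Step 5**
Reactants: 8 4-bromophenol; 9 isoprene
Product: 11 6-bromo-2,2-dimethylchromane, via ortho-prenylphenol 10 (not isolated)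
Conditions: AgOTf (5 mol%), isoprene added slowly, ClCH2CH2Cl, rt to 40 °C
Reagents that add atoms: isoprene (compound 9), C=CC(C)=C
Why: Acid-catalysed Friedel–Crafts ortho-prenylation of the phenol (para position blocked by Br) followed by Markovnikov hydroalkoxylation of the trisubstituted alkene is the known one-pot phenol/isoprene annulation to 2,2-dimethylchromanes.

**Step 6**
Reactants: 11 6-bromo-2,2-dimethylchromane
Product: 12 6-bromo-8-iodo-2,2-dimethylchromane
Conditions: NIS, TFA (cat.), MeCN, rt to 50 °C
Reagents that add atoms: N-iodosuccinimide, O=C1CCC(=O)N1I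
Why: Electrophilic aromatic iodination is directed by the ring oxygen, and with the para position held by bromine only C8 is ortho to it.

**Step 7**
Reactants: 12 6-bromo-8-iodo-2,2-dimethylchromane; 13 1-bromo-3-methylbut-2-ene
Product: 15 6-bromo-2,2-dimethyl-8-(3-methylbut-2-en-1-yl)chromane, via arylmagnesium chloride 14 (not isolated)
Conditions: i-PrMgCl·LiCl, THF, −20 °C; then CuBr·SMe2 (10 mol%), prenyl bromide, −20 to 0 °C
Reagents that add atoms: 1-bromo-3-methylbut-2-ene (compound 13), CC(C)=CCBr
Why: Iodine–magnesium exchange is much faster at C–I than at C–Br and is helped by the ortho oxygen, and the copper-catalysed allylic substitution should occur at the primary α-carbon of prenyl bromide because the γ-carbon is fully substituted.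

**Step 8**
Reactants: 15 6-bromo-2,2-dimethyl-8-(3-methylbut-2-en-1-yl)chromane
Product: 18 [2,2-dimethyl-8-(3-methylbut-2-en-1-yl)chroman-6-yl]boronic acid, via aryllithium 16 (not isolated), via lithium triisopropoxyborate 17 (not isolated)
Conditions: n-BuLi, THF, −78 °C; B(Oi-Pr)3, −78 °C to rt; 1 M HCl (aq), 0 °C, brief
Reagents that add atoms: triisopropyl borate, CC(C)OB(OC(C)C)OC(C)C; water, O
Why: Bromine–lithium exchange at −78 °C, trapping with the borate ester and mild hydrolysis is the standard aryl bromide to arylboronic acid sequence, and the ether and trisubstituted alkene are inert to it.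

**Step 9**
Reactants: 7 7-(methoxymethoxy)-8-(3-methylbut-2-en-1-yl)-4H-chromen-4-one; 18 [2,2-dimethyl-8-(3-methylbut-2-en-1-yl)chroman-6-yl]boronic acid
Product: 19 (2S)-2-[2,2-dimethyl-8-(3-methylbut-2-en-1-yl)chroman-6-yl]-7-(methoxymethoxy)-8-(3-methylbut-2-en-1-yl)chroman-4-one
Conditions: Pd(OCOCF3)2 (5–10 mol%), (R)-4-tert-butyl-2-(pyridin-2-yl)-4,5-dihydrooxazole (6–12 mol%), NH4PF6 (30 mol%), H2O (5 equiv), 18 (2 equiv), ClCH2CH2Cl, 60 °C
Reagents that add atoms: [2,2-dimethyl-8-(3-methylbut-2-en-1-yl)chroman-6-yl]boronic acid (compound 18), CC(C)=CCc1cc(B(O)O)cc2c1OC(C)(C)CC2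
Why: Transmetalation of 18 to the cationic ligand-bound Pd(II) gives an aryl–palladium species that binds the C2=C3 bond of 7 and inserts it, placing the aryl group on C2 and palladium on C3; water then protonates the palladium enolate, releasing the flavanone and a Pd(II) hydroxide that transmetalates again, so no oxidant is needed. The closest known reaction type is the Pd(II)/pyridine–oxazoline-catalysed asymmetric conjugate addition of arylboronic acids to chromones, which gives flavanones directly. No ring is closed: the pyranone ring of 7 is kept and only its C2=C3 bond is saturated. The new C2 stereocentre is under catalyst control, the tert-butyl group of the oxazoline differentiating the two chromone orientations in the insertion transition state, so that the (R)-ligand should deliver the aryl group to the Re face of C2 and give (2S). The step needs 1,4- over 1,2-addition and reaction at the enone rather than at either prenyl alkene; this should be secured because the polarised vinylogous ester is the only electron-poor alkene present, the MOM cap removes the phenol that could add to the 8-prenyl group under Pd(II), and the boron-bearing carbon has no ortho substituent. Protonation of the enolate should outrun β-hydride elimination to the flavone, and the non-basic medium should keep the new benzylic ether centre from racemising by retro-oxa-Michael opening.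

**Step 10**
Reactants: 19 (2S)-2-[2,2-dimethyl-8-(3-methylbut-2-en-1-yl)chroman-6-yl]-7-(methoxymethoxy)-8-(3-methylbut-2-en-1-yl)chroman-4-one
Product: 20 (2S)-2-[2,2-dimethyl-8-(3-methylbut-2-en-1-yl)chroman-6-yl]-7-hydroxy-8-(3-methylbut-2-en-1-yl)chroman-4-one
Conditions: 3 M HCl (aq)–MeOH (1:5), 45 °C, stopped at full conversion
Reagents that add atoms: none
Why: Acid-catalysed acetal exchange with methanol frees the C7 phenol; brief dilute acid of this kind is the usual MOM removal for prenylated flavonoids, and C2 is not epimerised because ring opening of flavanones is a base-promoted process.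

**Compound list**
1 | 7-hydroxy-4H-chromen-4-one | O=c1ccoc2cc(O)ccc12 | starting material
2 | 3-chloro-3-methylbut-1-yne | CC(C)(Cl)C#C | starting material
3 | 7-[(2-methylbut-3-yn-2-yl)oxy]-4H-chromen-4-one | C#CC(C)(C)Oc1ccc2c(c1)occc2=O | intermediate
4 | 7-[(2-methylbut-3-en-2-yl)oxy]-4H-chromen-4-one | C=CC(C)(C)Oc1ccc2c(c1)occc2=O | intermediate
5 | 8-(3-methylbut-2-en-1-yl)-8H-chromene-4,7-dione (ortho-dienone, not isolated) | CC(C)=CCC1C(=O)C=CC2=C1OC=CC2=O | intermediate
6 | 7-hydroxy-8-(3-methylbut-2-en-1-yl)-4H-chromen-4-one | CC(C)=CCc1c(O)ccc2c1occc2=O | intermediate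
7 | 7-(methoxymethoxy)-8-(3-methylbut-2-en-1-yl)-4H-chromen-4-one | CC(C)=CCc1c(OCOC)ccc2c1occc2=O | intermediate
8 | 4-bromophenol | Oc1ccc(Br)cc1 | starting material
9 | isoprene (2-methylbuta-1,3-diene) | C=CC(C)=C | starting material
10 | 4-bromo-2-(3-methylbut-2-en-1-yl)phenol (not isolated) | CC(C)=CCc1cc(Br)ccc1O | intermediate
11 | 6-bromo-2,2-dimethylchromane | CC1(C)CCc2cc(Br)ccc2O1 | intermediate
12 | 6-bromo-8-iodo-2,2-dimethylchromane | CC1(C)CCc2cc(Br)cc(I)c2O1 | intermediate
13 | 1-bromo-3-methylbut-2-ene (prenyl bromide) | CC(C)=CCBr | starting material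
14 | (6-bromo-2,2-dimethylchroman-8-yl)magnesium chloride (not isolated) | CC1(C)CCc2cc(Br)cc([Mg]Cl)c2O1 | intermediate
15 | 6-bromo-2,2-dimethyl-8-(3-methylbut-2-en-1-yl)chromane | CC(C)=CCc1cc(Br)cc2c1OC(C)(C)CC2 | intermediate
16 | [2,2-dimethyl-8-(3-methylbut-2-en-1-yl)chroman-6-yl]lithium (not isolated) | [Li]c1cc(CC=C(C)C)c2OC(C)(C)CCc2c1 | intermediate
17 | lithium triisopropoxy[2,2-dimethyl-8-(3-methylbut-2-en-1-yl)chroman-6-yl]borate (not isolated) | [Li+].CC(C)O[B-](OC(C)C)(OC(C)C)c1cc(CC=C(C)C)c2OC(C)(C)CCc2c1 | intermediate
18 | [2,2-dimethyl-8-(3-methylbut-2-en-1-yl)chroman-6-yl]boronic acid | CC(C)=CCc1cc(B(O)O)cc2c1OC(C)(C)CC2 | intermediate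
19 | (2S)-2-[2,2-dimethyl-8-(3-methylbut-2-en-1-yl)chroman-6-yl]-7-(methoxymethoxy)-8-(3-methylbut-2-en-1-yl)chroman-4-one | CC(C)=CCc1cc([C@@H]2CC(=O)c3ccc(OCOC)c(CC=C(C)C)c3O2)cc2c1OC(C)(C)CC2 | intermediate
20 | (2S)-2-[2,2-dimethyl-8-(3-methylbut-2-en-1-yl)chroman-6-yl]-7-hydroxy-8-(3-methylbut-2-en-1-yl)chroman-4-one | CC(C)=CCc1cc([C@@H]2CC(=O)c3ccc(O)c(CC=C(C)C)c3O2)cc2c1OC(C)(C)CC2 | target

**Totals**
Total steps: 10. Longest linear sequence: 6 steps (steps 1–4, 9, 10; the branch through steps 5–8, 9, 10 is equally long).

**Steps most likely to fail**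

Step 9. The electron-rich chromone may insert too slowly, so that protodeboronation of the electron-rich boronic acid or palladium chemistry at the prenyl alkenes takes over, or facial selectivity may be insufficient. The fallback builds the flavanone by the chalcone route and separates the enantiomers; it sets out from 7 and 15 and comes back at 19. Chromone 7 is opened with aqueous NaOH in refluxing EtOH (hydroxide addition at C2, then retro-Claisen loss of formate) to 1-[2-hydroxy-4-(methoxymethoxy)-3-(3-methylbut-2-en-1-yl)phenyl]ethan-1-one F1. Bromide 15 is converted by Br/Li exchange (n-BuLi, THF, −78 °C) and DMF quench into 2,2-dimethyl-8-(3-methylbut-2-en-1-yl)chromane-6-carbaldehyde F2. Claisen–Schmidt condensation of F1 with F2 (KOH, EtOH, rt) should give the (E)-2'-hydroxychalcone F3, which NaOAc in refluxing EtOH should close by intramolecular oxa-Michael addition to the racemic MOM-protected flavanone F4. Preparative HPLC on a chiral polysaccharide phase then gives 19; the (R)-enantiomer F5 is returned to the NaOAc equilibration, which racemises it through the chalcone.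

Step 3. The rearrangement may partly go to C6, or the tertiary allyl ether may fragment to the phenol and isoprene on heating. The fallback installs the prenyl group by cross-coupling; it sets out from 1 and comes back at 7. Iodination of 1 (NIS, DMF, 0 °C to rt), expected ortho to the phenol at C8 for the same bond-fixation reason, gives 7-hydroxy-8-iodo-4H-chromen-4-one F6. MOMCl/K2CO3 in acetone gives 8-iodo-7-(methoxymethoxy)-4H-chromen-4-one F7. Stille coupling of F7 with tributyl(3-methylbut-2-en-1-yl)stannane (Pd(PPh3)4, DMF, 90 °C) should give 7.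

Step 10. The acid may add the freed C7 phenol across the neighbouring prenyl alkene (closing a dimethylpyran ring) or hydrate or hydrochlorinate a prenyl group before the acetal is fully cleaved. The fallback uses a fluoride-labile cap instead; it sets out from 6 and comes back at 20. Silylation of 6 (TIPSCl, imidazole, DMF, rt) gives 8-(3-methylbut-2-en-1-yl)-7-[(triisopropylsilyl)oxy]-4H-chromen-4-one F8. The conjugate arylation of F8 with 18 under the step 9 conditions should give the (2S)-7-triisopropylsilyloxy flavanone F9. TBAF buffered with AcOH in THF at 0 °C should then release 20 without acid and without free base.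

**Further compounds**
F1 | step 9 | 1-[2-hydroxy-4-(methoxymethoxy)-3-(3-methylbut-2-en-1-yl)phenyl]ethan-1-one | CC(=O)c1ccc(OCOC)c(CC=C(C)C)c1O
F2 | step 9 | 2,2-dimethyl-8-(3-methylbut-2-en-1-yl)chromane-6-carbaldehyde | CC(C)=CCc1cc(C=O)cc2c1OC(C)(C)CC2
F3 | step 9 | (E)-3-[2,2-dimethyl-8-(3-methylbut-2-en-1-yl)chroman-6-yl]-1-[2-hydroxy-4-(methoxymethoxy)-3-(3-methylbut-2-en-1-yl)phenyl]prop-2-en-1-one | CC(C)=CCc1cc(/C=C/C(=O)c3ccc(OCOC)c(CC=C(C)C)c3O)cc2c1OC(C)(C)CC2
F4 | step 9 | racemic 2-[2,2-dimethyl-8-(3-methylbut-2-en-1-yl)chroman-6-yl]-7-(methoxymethoxy)-8-(3-methylbut-2-en-1-yl)chroman-4-one | CC(C)=CCc1cc(C2CC(=O)c3ccc(OCOC)c(CC=C(C)C)c3O2)cc2c1OC(C)(C)CC2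
F5 | step 9 | (2R)-2-[2,2-dimethyl-8-(3-methylbut-2-en-1-yl)chroman-6-yl]-7-(methoxymethoxy)-8-(3-methylbut-2-en-1-yl)chroman-4-one | CC(C)=CCc1cc([C@H]2CC(=O)c3ccc(OCOC)c(CC=C(C)C)c3O2)cc2c1OC(C)(C)CC2
F6 | step 3 | 7-hydroxy-8-iodo-4H-chromen-4-one | O=c1ccoc2c(I)c(O)ccc12
F7 | step 3 | 8-iodo-7-(methoxymethoxy)-4H-chromen-4-one | COCOc1ccc2c(c1I)occc2=O
F8 | step 10 | 8-(3-methylbut-2-en-1-yl)-7-[(triisopropylsilyl)oxy]-4H-chromen-4-one | CC(C)=CCc1c(O[Si](C(C)C)(C(C)C)C(C)C)ccc2c1occc2=O
F9 | step 10 | (2S)-2-[2,2-dimethyl-8-(3-methylbut-2-en-1-yl)chroman-6-yl]-8-(3-methylbut-2-en-1-yl)-7-[(triisopropylsilyl)oxy]chroman-4-one | CC(C)=CCc1cc([C@@H]2CC(=O)c3ccc(O[Si](C(C)C)(C(C)C)C(C)C)c(CC=C(C)C)c3O2)cc2c1OC(C)(C)CC2
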